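**Plan**

1. Retrosynthetic cuts, in order: C4–C4a of ring C (Friedel–Crafts acylation), O1–C2 (Mitsunobu etherification), C2–C3 (allylboration of an aryl aldehyde) and the C3'–C8'' biaryl bond (Suzuki–Miyaura coupling). This leads back to apigenin, 3-bromo-4-hydroxybenzaldehyde and 3,5-dimethoxyphenol.
2. Forward order: the intact, O-benzylated flavone is joined to ring B first. Then C2–C3 and O1–C2 are made, the allyl group is cut down to the C4 acid, ring C is closed last, and all protecting groups leave in one operation.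
3. Enabling feature: ring A hangs on O1 through C8a and carries oxygen at C5 and C7. With both as methoxy groups, the 3,5-dimethoxyphenoxy ring has two equivalent ortho carbons, each activated by three oxygens, and either one becomes C4a. After closure only the C5 methoxy group lies peri to the C4 ketone, so chelation removes it and leaves the C7 methyl ether.
4. Reinforcement: the C4' oxygen of ring B is held as an acetate from the aldehyde stage to the end, so that the benzylic C2–O bond para to it does not ionise during the substitution or the acidic ring closure.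
5. Stereochemistry: C2 is the only stereocentre. A chiral phosphoric acid sets the (R)-carbinol in the allylboration, and the Mitsunobu reaction inverts it to the (S) configuration of the target.

Key step: step 10

Numbering and abbreviation: flavanone atoms are O1, C2, C3, C4, C4a–C8a, with ring B as C1'–C6'; flavone atoms are double-primed. Fl stands for the 5,7-bis(benzyloxy)-2-[4-(benzyloxy)phenyl]-4-oxo-4H-chromen-8-yl group.

Assumption: the C3'–C8'' axis has three ortho substituents and is taken to rotate on the laboratory timescale, since the target is drawn without axial configuration; slowly exchanging rotamers may broaden spectra but are one compound.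

**Route**

Step 1
Reactants: 1 apigenin
Product: 2 5,7-bis(benzyloxy)-2-[4-(benzyloxy)phenyl]-4H-chromen-4-one
Conditions: BnBr (4 equiv), K2CO3, DMF, 80 °C
Reagents that add atoms: benzyl bromide, BrCc1ccccc1
Why: Williamson etherification of the three phenoxides, with heating to reach the hydrogen-bonded C5'' hydroxyl, gives benzyl ethers that should survive every later step and leave together at the end.

Step 2
Reactants: 2 5,7-bis(benzyloxy)-2-[4-(benzyloxy)phenyl]-4H-chromen-4-one
Product: 3 5,7-bis(benzyloxy)-2-[4-(benzyloxy)phenyl]-8-iodo-4H-chromen-4-one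
Conditions: NIS (1.2 equiv), DMF, rt → 50 °C
Reagents that add atoms: N-iodosuccinimide, O=C1CCC(=O)N1I
Why: Electrophilic aromatic iodination of a 5,7-dialkoxyflavone, which with O5'' alkylated is expected at C8'' (ortho to O7'' and O1'', para to O5'') and not at C6'', which is flanked by two benzyloxy groups.

Step 3
Reactants: 4 3-bromo-4-hydroxybenzaldehyde
Product: 5 4-hydroxy-3-(4,4,5,5-tetramethyl-1,3,2-dioxaborolan-2-yl)benzaldehyde
Conditions: B2pin2 (1.3 equiv), PdCl2(dppf) [dppf = 1,1'-bis(diphenylphosphino)ferrocene] (3 mol %), KOAc (3 equiv), 1,4-dioxane, 85 °C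
Reagents that add atoms: bis(pinacolato)diboron, CC1(C)OB(OC1(C)C)B1OC(C)(C)C(C)(C)O1
Why: Miyaura borylation of an aryl bromide, whose weakly basic acetate conditions tolerate the free phenol and the aldehyde.

Step 4
Reactants: 3 5,7-bis(benzyloxy)-2-[4-(benzyloxy)phenyl]-8-iodo-4H-chromen-4-one; 5 4-hydroxy-3-(4,4,5,5-tetramethyl-1,3,2-dioxaborolan-2-yl)benzaldehyde
Product: 6 4-hydroxy-3-Fl-benzaldehyde
Conditions: Pd(OAc)2 (5 mol %), 2-dicyclohexylphosphino-2',6'-dimethoxybiphenyl (SPhos, 10 mol %), K3PO4 (3 equiv), toluene/H2O 5:1, 90 °C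
Reagents that add atoms: none
Why: Suzuki–Miyaura coupling, in which the bulky electron-rich biarylphosphine should carry oxidative addition and transmetalation at the doubly ortho-substituted iodide, forms the C3'–C8'' bond while the phenol stays free for acylation afterwards.

Step 5
Reactants: 6 4-hydroxy-3-Fl-benzaldehyde
Product: 7 4-formyl-2-Fl-phenyl acetate
Conditions: Ac2O (1.5 equiv), pyridine, 4-(dimethylamino)pyridine (cat.), CH2Cl2, 0 °C → rt
Reagents that add atoms: acetic anhydride, CC(=O)OC(C)=O
Why: Nucleophile-catalysed O-acylation of the phenol turns the donating C4' oxygen into a weakly withdrawing acetoxy group, which is what protects the future C2–O1 bond from ionisation in steps 7, 10 and 11.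

Step 6
Reactants: 7 4-formyl-2-Fl-phenyl acetate
Product: 9 4-[(1R)-1-hydroxybut-3-en-1-yl]-2-Fl-phenyl acetate, via pinacol borate ester 8 (not isolated)
Conditions: allylB(pin) (1.3 equiv), (R)-3,3'-bis(2,4,6-triisopropylphenyl)-1,1'-binaphthyl-2,2'-diyl hydrogen phosphate [(R)-TRIP] (5 mol %), toluene, −30 °C; aq. NaHCO3 work-up
Reagents that add atoms: allylboronic acid pinacol ester, C=CCB1OC(C)(C)C(C)(C)O1
Why: Chiral phosphoric acid-catalysed allylboration of an aromatic aldehyde through a closed chair transition state, in which the (R)-acid bound to the boronate oxygen and the formyl hydrogen is expected to direct allyl transfer to the Re face and so give the (R)-carbinol, under neutral conditions that spare the aryl acetate.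

Step 7
Reactants: 9 4-[(1R)-1-hydroxybut-3-en-1-yl]-2-Fl-phenyl acetate; 10 3,5-dimethoxyphenol
Product: 12 4-[(1S)-1-(3,5-dimethoxyphenoxy)but-3-en-1-yl]-2-Fl-phenyl acetate, via alkoxytriphenylphosphonium phenoxide 11 (not isolated)
Conditions: PPh3 (1.5 equiv), DIAD (1.5 equiv, slow addition), 10 (1.5 equiv), toluene, 0 °C → rt
Reagents that add atoms: none
Why: Mitsunobu etherification, in which the phenoxide displaces triphenylphosphine oxide from the oxyphosphonium ion in an SN2 step and inverts the carbinol carbon from R to S, the para acetoxy group and the non-polar solvent disfavouring a competing ionisation that would erode the inversion.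

Step 8
Reactants: 12 4-[(1S)-1-(3,5-dimethoxyphenoxy)but-3-en-1-yl]-2-Fl-phenyl acetate
Product: 14 4-[(1S)-1-(3,5-dimethoxyphenoxy)-3-oxopropyl]-2-Fl-phenyl acetate, via diol 13 (not isolated)
Conditions: OsO4 (2 mol %), NaIO4 (4 equiv), 2,6-lutidine (2 equiv), 1,4-dioxane/H2O 3:1, rt; crude aldehyde used at once
Reagents that add atoms: osmium tetroxide, O=[Os](=O)(=O)=O (source of the aldehyde oxygen; re-formed by sodium periodate, [Na+].[O-]I(=O)(=O)=O)
Why: Lemieux–Johnson oxidation, in which the terminal alkene is dihydroxylated faster than the electron-poor conjugated C2''=C3'' bond and the diol is cleaved by periodate, brings the chain to the length and aldehyde level of C4 without touching the stereocentre.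

Step 9
Reactants: 14 4-[(1S)-1-(3,5-dimethoxyphenoxy)-3-oxopropyl]-2-Fl-phenyl acetate
Product: 15 (3S)-3-(4-acetoxy-3-Fl-phenyl)-3-(3,5-dimethoxyphenoxy)propanoic acid
Conditions: NaClO2 (3 equiv), NaH2PO4 (4 equiv), 2-methyl-2-butene (20 equiv), t-BuOH/THF/H2O, 0 °C → rt
Reagents that add atoms: sodium chlorite, [Na+].[O-]Cl=O
Why: Pinnick oxidation at about pH 4 converts the aldehyde to the acid without base-induced loss of the β-aryloxy group, and the alkene scavenger takes up hypochlorous acid before it can chlorinate the dimethoxyphenoxy ring.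

Step 10
Reactants: 15 (3S)-3-(4-acetoxy-3-Fl-phenyl)-3-(3,5-dimethoxyphenoxy)propanoic acid
Product: 17 (2S)-2-(4-acetoxy-3-Fl-phenyl)-5,7-dimethoxychroman-4-one, via mixed trifluoroacetic anhydride 16 (not isolated)
Conditions: (CF3CO)2O (2 equiv), CH2Cl2 (0.02 M), 0 °C → rt; aq. NaHCO3 quench
Reagents that add atoms: none
Why: Trifluoroacetic anhydride converts the acid into mixed anhydride 16, whose acyl carbon (future C4) is attacked by one of the two equivalent ortho carbons of the 3,5-dimethoxyphenoxy ring (future C4a), each ortho to O1 and to one methoxy group and para to the other, and loss of the proton gives the aryl ketone; this is the intramolecular Friedel–Crafts acylation known for turning 3-aryloxypropanoic acids into chroman-4-ones. Ring C closes as a six-membered ring in a 6-exo-trig sense at the acyl carbon, the equally activated para carbon being out of reach of the three-atom tether. No stereocentre is formed, and C2 should pass through unchanged because none of its bonds takes part and no base is present to open the product by a retro-oxa-Michael reaction. The step needs a single site of acylation, which the mirror symmetry of the phenoxy ring secures, and an intact benzylic C2–O1 bond, which the C4' acetate secures by making ring B too electron-poor to support ionisation by the trifluoroacetic acid set free. The arene is reactive enough that no strong Lewis acid should be required, and the small excess of anhydride at 0 °C and high dilution is meant to keep C-trifluoroacetylation and intermolecular acylation from competing.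

Step 11
Reactants: 17 (2S)-2-(4-acetoxy-3-Fl-phenyl)-5,7-dimethoxychroman-4-one
Product: 19 (2S)-2-{3-[5,7-dihydroxy-2-(4-hydroxyphenyl)-4-oxo-4H-chromen-8-yl]-4-hydroxyphenyl}-5-hydroxy-7-methoxychroman-4-one, via 4'-O-acetyl tetraphenol 18 (not isolated)
Conditions: BCl3 (1 M in CH2Cl2, 10 equiv), pentamethylbenzene (10 equiv), CH2Cl2, −78 → 0 °C; then MeOH, rt → 40 °C
Reagents that add atoms: none
Why: Lewis-acid ether cleavage, in which BCl3 removes the three benzyl groups as cations trapped by pentamethylbenzene and, through a six-membered boron chelate between O5 and the C4 carbonyl, the C5 methyl group, while the C7 methyl ether has no chelating partner and should remain; the HCl formed on the methanol quench then transesterifies the aryl acetate, so that no base touches the flavanone and ring B stays deactivated for as long as the Lewis acid is present.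

**Compound list**

1 | apigenin, 5,7-dihydroxy-2-(4-hydroxyphenyl)-4H-chromen-4-one | O=c1cc(-c2ccc(O)cc2)oc2cc(O)cc(O)c12 | starting material
2 | 5,7-bis(benzyloxy)-2-[4-(benzyloxy)phenyl]-4H-chromen-4-one | O=c1cc(-c2ccc(OCc3ccccc3)cc2)oc2cc(OCc3ccccc3)cc(OCc3ccccc3)c12 | intermediate
3 | 5,7-bis(benzyloxy)-2-[4-(benzyloxy)phenyl]-8-iodo-4H-chromen-4-one | O=c1cc(-c2ccc(OCc3ccccc3)cc2)oc2c(I)c(OCc3ccccc3)cc(OCc3ccccc3)c12 | intermediate
4 | 3-bromo-4-hydroxybenzaldehyde | O=Cc1ccc(O)c(Br)c1 | starting material
5 | 4-hydroxy-3-(4,4,5,5-tetramethyl-1,3,2-dioxaborolan-2-yl)benzaldehyde | O=Cc1ccc(O)c(B2OC(C)(C)C(C)(C)O2)c1 | intermediate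
6 | 4-hydroxy-3-Fl-benzaldehyde | O=Cc1ccc(O)c(-c2c(OCc3ccccc3)cc(OCc3ccccc3)c3c(=O)cc(-c4ccc(OCc5ccccc5)cc4)oc23)c1 | intermediate
7 | 4-formyl-2-Fl-phenyl acetate | O=Cc1ccc(OC(C)=O)c(-c2c(OCc3ccccc3)cc(OCc3ccccc3)c3c(=O)cc(-c4ccc(OCc5ccccc5)cc4)oc23)c1 | intermediate
8 | pinacol borate ester of carbinol 9, (R) at the carbinol carbon | C=CC[C@@H](OB1OC(C)(C)C(C)(C)O1)c1ccc(OC(C)=O)c(-c2c(OCc3ccccc3)cc(OCc3ccccc3)c3c(=O)cc(-c4ccc(OCc5ccccc5)cc4)oc23)c1 | intermediate (not isolated)
9 | 4-[(1R)-1-hydroxybut-3-en-1-yl]-2-Fl-phenyl acetate | C=CC[C@@H](O)c1ccc(OC(C)=O)c(-c2c(OCc3ccccc3)cc(OCc3ccccc3)c3c(=O)cc(-c4ccc(OCc5ccccc5)cc4)oc23)c1 | intermediate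
10 | 3,5-dimethoxyphenol | COc1cc(O)cc(OC)c1 | starting material
11 | {(1R)-1-[4-acetoxy-3-Fl-phenyl]but-3-en-1-yloxy}triphenylphosphonium 3,5-dimethoxyphenoxide | C=CC[C@@H](O[P+](c1ccccc1)(c1ccccc1)c1ccccc1)c1ccc(OC(C)=O)c(-c2c(OCc3ccccc3)cc(OCc3ccccc3)c3c(=O)cc(-c4ccc(OCc5ccccc5)cc4)oc23)c1.COc1cc([O-])cc(OC)c1 | intermediate (not isolated)
12 | 4-[(1S)-1-(3,5-dimethoxyphenoxy)but-3-en-1-yl]-2-Fl-phenyl acetate | C=CC[C@H](Oc1cc(OC)cc(OC)c1)c1ccc(OC(C)=O)c(-c2c(OCc3ccccc3)cc(OCc3ccccc3)c3c(=O)cc(-c4ccc(OCc5ccccc5)cc4)oc23)c1 | intermediate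
13 | 4-[(1S)-1-(3,5-dimethoxyphenoxy)-3,4-dihydroxybutyl]-2-Fl-phenyl acetate, both epimers at the new carbinol carbon | OCC(O)C[C@H](Oc1cc(OC)cc(OC)c1)c1ccc(OC(C)=O)c(-c2c(OCc3ccccc3)cc(OCc3ccccc3)c3c(=O)cc(-c4ccc(OCc5ccccc5)cc4)oc23)c1 | intermediate (not isolated)
14 | 4-[(1S)-1-(3,5-dimethoxyphenoxy)-3-oxopropyl]-2-Fl-phenyl acetate | O=CC[C@H](Oc1cc(OC)cc(OC)c1)c1ccc(OC(C)=O)c(-c2c(OCc3ccccc3)cc(OCc3ccccc3)c3c(=O)cc(-c4ccc(OCc5ccccc5)cc4)oc23)c1 | intermediate
15 | (3S)-3-(4-acetoxy-3-Fl-phenyl)-3-(3,5-dimethoxyphenoxy)propanoic acid | OC(=O)C[C@H](Oc1cc(OC)cc(OC)c1)c1ccc(OC(C)=O)c(-c2c(OCc3ccccc3)cc(OCc3ccccc3)c3c(=O)cc(-c4ccc(OCc5ccccc5)cc4)oc23)c1 | intermediate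
16 | mixed anhydride of acid 15 with trifluoroacetic acid, (3S) | O=C(OC(=O)C(F)(F)F)C[C@H](Oc1cc(OC)cc(OC)c1)c1ccc(OC(C)=O)c(-c2c(OCc3ccccc3)cc(OCc3ccccc3)c3c(=O)cc(-c4ccc(OCc5ccccc5)cc4)oc23)c1 | intermediate (not isolated)
17 | (2S)-2-(4-acetoxy-3-Fl-phenyl)-5,7-dimethoxychroman-4-one | COc1cc(OC)c2c(c1)O[C@H](c1ccc(OC(C)=O)c(-c3c(OCc4ccccc4)cc(OCc4ccccc4)c4c(=O)cc(-c5ccc(OCc6ccccc6)cc5)oc34)c1)CC2=O | intermediate
18 | (2S)-2-{4-acetoxy-3-[5,7-dihydroxy-2-(4-hydroxyphenyl)-4-oxo-4H-chromen-8-yl]phenyl}-5-hydroxy-7-methoxychroman-4-one | COc1cc(O)c2c(c1)O[C@H](c1ccc(OC(C)=O)c(-c3c(O)cc(O)c4c(=O)cc(-c5ccc(O)cc5)oc34)c1)CC2=O | intermediate (not isolated)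
19 | (2S)-2-{3-[5,7-dihydroxy-2-(4-hydroxyphenyl)-4-oxo-4H-chromen-8-yl]-4-hydroxyphenyl}-5-hydroxy-7-methoxychroman-4-one (CNP0107492.1) | COc1cc(O)c2c(c1)O[C@H](c1ccc(O)c(-c3c(O)cc(O)c4c(=O)cc(-c5ccc(O)cc5)oc34)c1)CC2=O | target

**Count and risks**

Total step count: 11. Longest linear sequence: 10 steps (apigenin 1 through steps 1, 2 and 4–11); the ring B branch from 4 is 9 steps.

Steps most likely to fail:

Step 7 (Mitsunobu etherification). The oxyphosphonium ion may ionise at the benzylic carbon before the phenoxide arrives, which would erode the inversion. Elimination to the aryl diene or acetyl transfer from ring B to the phenoxide may also drain material. The fallback makes the O1–C2 bond at the arene carbon instead of at the stereocentre, so the carbinol C–O bond is never broken. It sets out from aldehyde 7, which is allylborated as in step 6 but with the (S)-enantiomer of the phosphoric acid. This should give the (S)-configured pinacol borate ester F1 and, on hydrolysis, 4-[(1S)-1-hydroxybut-3-en-1-yl]-2-Fl-phenyl acetate F2. Chan–Lam O-arylation of F2 with potassium (3,5-dimethoxyphenyl)trifluoroborate (Cu(OAc)2·H2O cat., 4-(dimethylamino)pyridine, 4 Å molecular sieves, O2, CH2Cl2, rt) should then give the aryl ether with retention. The route is rejoined at compound 12.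

Step 10 (Friedel–Crafts closure). C-trifluoroacetylation of the trioxygenated ring may compete with ring closure, or the trifluoroacetic acid set free may cleave the C2–O1 bond, giving the cinnamic acid or loss of configuration. The fallback keeps the C4–C4a bond formation but removes both the trifluoroacetyl donor and free Brønsted acid. It sets out from acid 15, which is converted under neutral conditions with 1-chloro-N,N,2-trimethylprop-1-en-1-amine (CH2Cl2, 0 °C) into (3S)-3-(4-acetoxy-3-Fl-phenyl)-3-(3,5-dimethoxyphenoxy)propanoyl chloride F3. F3 is cyclised through its acyl triflate with silver trifluoromethanesulfonate (AgO3SCF3) buffered by 2,6-di-tert-butyl-4-methylpyridine (CH2Cl2, −78 → −20 °C). The route is rejoined at compound 17.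

Step 4 (Suzuki–Miyaura coupling). Protodeboronation of the ortho-hydroxy, para-formyl boronate 5 may outrun the slow transmetalation onto the hindered 8-flavonyl palladium intermediate, and hydrodeiodination of 3 may follow. The fallback reverses the polarity of the coupling. It sets out from iodide 3, which is borylated (B2pin2, PdCl2(dppf), KOAc, DMSO, 90 °C) to 5,7-bis(benzyloxy)-2-[4-(benzyloxy)phenyl]-8-(4,4,5,5-tetramethyl-1,3,2-dioxaborolan-2-yl)-4H-chromen-4-one F4. F4 is coupled with the unprotected bromide 4, a well-behaved electrophile activated by its para-formyl group (Pd(OAc)2, SPhos, K3PO4, 1,4-dioxane/H2O, 90 °C). The route is rejoined at compound 6.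

**Further compounds**

F1 | step 7 | pinacol borate ester of F2, (S) at the carbinol carbon | C=CC[C@H](OB1OC(C)(C)C(C)(C)O1)c1ccc(OC(C)=O)c(-c2c(OCc3ccccc3)cc(OCc3ccccc3)c3c(=O)cc(-c4ccc(OCc5ccccc5)cc4)oc23)c1
F2 | step 7 | 4-[(1S)-1-hydroxybut-3-en-1-yl]-2-Fl-phenyl acetate | C=CC[C@H](O)c1ccc(OC(C)=O)c(-c2c(OCc3ccccc3)cc(OCc3ccccc3)c3c(=O)cc(-c4ccc(OCc5ccccc5)cc4)oc23)c1
F3 | step 10 | (3S)-3-(4-acetoxy-3-Fl-phenyl)-3-(3,5-dimethoxyphenoxy)propanoyl chloride | O=C(Cl)C[C@H](Oc1cc(OC)cc(OC)c1)c1ccc(OC(C)=O)c(-c2c(OCc3ccccc3)cc(OCc3ccccc3)c3c(=O)cc(-c4ccc(OCc5ccccc5)cc4)oc23)c1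
F4 | step 4 | 5,7-bis(benzyloxy)-2-[4-(benzyloxy)phenyl]-8-(4,4,5,5-tetramethyl-1,3,2-dioxaborolan-2-yl)-4H-chromen-4-one | O=c1cc(-c2ccc(OCc3ccccc3)cc2)oc2c(B3OC(C)(C)C(C)(C)O3)c(OCc3ccccc3)cc(OCc3ccccc3)c12
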